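The route rests on disconnecting the pyranone ring (O1, C2, C3, C4, C4a, C8a) at O1–C2 and C3–C4 into a benzofuran-2,3-dione and buta-1,2-diene. In one nickel-catalysed operation the five-membered dione ring should lose its lactone carbonyl as CO and take up two allene carbons, expanding to the six-membered ring while the chiral ligand sets C2. The step exploits the aryl β-oxy ketone O1–C2–C3–C4(=O) of that ring, whose C2, C3 and both methyl carbons are one four-carbon allene held between an aroyl and an aryloxide. The precursor is the dione made with oxalyl chloride from a symmetric 3,5-dimethoxyphenol that already carries the (R)-octanoate chain.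

Key step: step 6

Assumption: the facial sense of the catalyst-controlled step 3 is assigned by analogy with the closest precedents; the ligand antipode written is the one taken to give the R centre, and its mirror image would be used if the sense proves opposite.

Step 1
Reactants: 1 4-hydroxy-2,6-dimethoxybenzaldehyde; 2 benzyl bromide
Product: 3 4-(benzyloxy)-2,6-dimethoxybenzaldehyde
Conditions: K2CO3, DMF, rt
Reagents that add atoms: none
Why: Williamson ether synthesis on the acidic para-phenol masks the oxygen that later becomes O1 during the olefination and Grignard steps.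

Step 2
Reactants: 3 4-(benzyloxy)-2,6-dimethoxybenzaldehyde; 4 trimethyl phosphonoacetate
Product: 5 methyl (E)-3-[4-(benzyloxy)-2,6-dimethoxyphenyl]prop-2-enoate
Conditions: NaH, THF, 0 to 50 °C
Reagents that add atoms: none
Why: Horner–Wadsworth–Emmons olefination with the stabilised phosphonate anion should give the (E)-enoate.

Step 3
Reactants: 5 methyl (E)-3-[4-(benzyloxy)-2,6-dimethoxyphenyl]prop-2-enoate; 6 n-pentylmagnesium bromide
Product: 7 methyl (3R)-3-[4-(benzyloxy)-2,6-dimethoxyphenyl]octanoate
Conditions: CuI (3 mol%), (S)-Tol-BINAP (4.5 mol%), t-BuOMe, −40 °C; aq NH4Cl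
Reagents that add atoms: none
Why: Copper-catalysed asymmetric conjugate addition of the Grignard reagent to the (E)-enoate, in which the chiral bisphosphine–copper complex should deliver pentyl to the Re face of C-β and so set the R benzylic centre.

Step 4
Reactants: 7 methyl (3R)-3-[4-(benzyloxy)-2,6-dimethoxyphenyl]octanoate
Product: 8 methyl (3R)-3-(4-hydroxy-2,6-dimethoxyphenyl)octanoate
Conditions: H2 (1 atm), Pd/C (10%), EtOAc–MeOH, rt
Reagents that add atoms: none
Why: Hydrogenolysis of the aryl benzyl ether liberates the phenol para to the side chain; no other group is reducible under these conditions.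

Step 5
Reactants: 8 methyl (3R)-3-(4-hydroxy-2,6-dimethoxyphenyl)octanoate; 9 oxalyl chloride
Product: 11 methyl (3R)-3-(4,6-dimethoxy-2,3-dioxo-2,3-dihydro-1-benzofuran-5-yl)octanoate, via aryl chlorooxalate 10 (not isolated)
Conditions: Et2O, 0 °C to reflux
Reagents that add atoms: none
Why: O-acylation of the phenol gives the aryl chlorooxalate, whose acid chloride should close by intramolecular Friedel–Crafts acylation at either of the two equivalent, doubly oxygen-activated ortho positions (the oxygen analogue of the Stollé isatin synthesis), so no regiochemical choice arises.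

Step 6
Reactants: 11 methyl (3R)-3-(4,6-dimethoxy-2,3-dioxo-2,3-dihydro-1-benzofuran-5-yl)octanoate; 12 buta-1,2-diene
Product: 13 methyl (3R)-3-[(2R)-5,7-dimethoxy-2-methyl-3-methylidene-4-oxo-3,4-dihydro-2H-chromen-6-yl]octanoate
Conditions: Ni(cod)2 (10 mol%), i-Pr-FOXAP {[2-(4-isopropyl-4,5-dihydrooxazol-2-yl)ferrocenyl]diphenylphosphine, 20 mol%, diastereomer with like central and planar descriptors, antipode chosen for the (2R)-chromanone}, toluene, 80 °C, dry-ice condenser, slow argon sweep
Reagents that add atoms: none
Why: Proposed new method: zerovalent nickel should insert into the lactone acyl–O1 bond of the α-keto lactone 11 and expel the lactone carbonyl as CO, leaving a five-membered aroyl–nickel–aryloxide metallacycle; the aroyl group should then add to the central carbon of the allene, and the resulting 2-aroyl-π-allyl nickel aryloxide should form the O1–C2 bond at its methyl-bearing terminus. The closest known reaction types are the nickel-catalysed decarbonylative alkyne annulation of thioisatins to thiochromones, the chromone synthesis from salicylic acid ketals and alkynes through the same aroyl–nickel–aryloxide metallacycle, and the enantioselective nickel–phosphinooxazoline annulations of monosubstituted allenes with benzotriazinones and phthalic anhydrides, which give the analogous 3-substituted 4-methylidene heterocycles. The pyranone ring is closed by C–O reductive elimination from a seven-membered oxa-nickelacycle, so the five-membered ring (O1, C2, C3, C3a, C7a of 11) grows by one atom: one carbonyl carbon leaves and two allene carbons enter. The C2 stereocentre is set by the chiral P,N ligand on nickel during allene insertion and C–O bond formation. The step needs aroyl-to-central-carbon and oxygen-to-substituted-terminus regioselectivity (secured by the methyl group of the allene, as in the precedents), a single decarbonylation, and no migration of the exocyclic alkene into the ring, which would erase C2; the methyl ester and aryl methyl ethers of 11 are inert to the catalyst, and the neutral, hydride-free medium should leave the methylidene in place.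

Step 7
Reactants: 13 methyl (3R)-3-[(2R)-5,7-dimethoxy-2-methyl-3-methylidene-4-oxo-3,4-dihydro-2H-chromen-6-yl]octanoate
Product: 15 methyl (3R)-3-[(2R,3R)-5,7-dimethoxy-2,3-dimethyl-4-oxo-3,4-dihydro-2H-chromen-6-yl]octanoate, via cis-2,3-dimethylchromanone 14 (not isolated)
Conditions: RhCl(PPh3)3 (5 mol%), H2 (1 atm), benzene–EtOH, rt; then Et3N, MeOH, rt
Reagents that add atoms: none
Why: Homogeneous rhodium-catalysed hydrogenation should reduce the unhindered 1,1-disubstituted exocyclic alkene from the face opposite the C2 methyl group (mainly cis), and amine-mediated enolisation then equilibrates C3 to the thermodynamically preferred 2,3-trans (diequatorial) isomer while C2, which has no acidic hydrogen, keeps its configuration.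

Step 8
Reactants: 15 methyl (3R)-3-[(2R,3R)-5,7-dimethoxy-2,3-dimethyl-4-oxo-3,4-dihydro-2H-chromen-6-yl]octanoate
Product: 16 methyl (3R)-3-[(2R,3R)-5-hydroxy-7-methoxy-2,3-dimethyl-4-oxo-3,4-dihydro-2H-chromen-6-yl]octanoate
Conditions: BCl3 (1.5 equiv), CH2Cl2, −78 to 0 °C; aq NaHCO3
Reagents that add atoms: none
Why: Chelation-controlled Lewis acid demethylation: only the 5-methoxy group peri to the C4 carbonyl can form the six-membered boron chelate that triggers chloride attack on methyl, so the 7-methoxy group and the methyl ester should remain.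

Step 9
Reactants: 16 methyl (3R)-3-[(2R,3R)-5-hydroxy-7-methoxy-2,3-dimethyl-4-oxo-3,4-dihydro-2H-chromen-6-yl]octanoate
Product: 17 methyl (3R)-3-[(2R,3R)-8-bromo-5-hydroxy-7-methoxy-2,3-dimethyl-4-oxo-3,4-dihydro-2H-chromen-6-yl]octanoate
Conditions: NBS (1.05 equiv), MeCN, 0 °C, dark
Reagents that add atoms: N-bromosuccinimide, BrN1C(=O)CCC1=O
Why: Electrophilic aromatic bromination at C8, the only unsubstituted ring position, which is para to the free phenol and ortho to two ether oxygens.

Step 10
Reactants: 17 methyl (3R)-3-[(2R,3R)-8-bromo-5-hydroxy-7-methoxy-2,3-dimethyl-4-oxo-3,4-dihydro-2H-chromen-6-yl]octanoate; 18 tributyl(3-methylbut-2-en-1-yl)stannane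
Product: 19 methyl (3R)-3-[(2R,3R)-5-hydroxy-7-methoxy-2,3-dimethyl-8-(3-methylbut-2-en-1-yl)-4-oxo-3,4-dihydro-2H-chromen-6-yl]octanoate
Conditions: Pd2(dba)3 (5 mol%), P(t-Bu)3 (12 mol%), toluene, 90 °C
Reagents that add atoms: none
Why: Stille cross-coupling of the aryl bromide with the prenylstannane under neutral conditions, the electron-rich bulky phosphine being chosen for oxidative addition at the doubly ortho-substituted bromide, should leave both stereocentres of the base-sensitive chromanone untouched.

Step 11
Reactants: 19 methyl (3R)-3-[(2R,3R)-5-hydroxy-7-methoxy-2,3-dimethyl-8-(3-methylbut-2-en-1-yl)-4-oxo-3,4-dihydro-2H-chromen-6-yl]octanoate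
Product: 20 (3R)-3-[(2R,3R)-5-hydroxy-7-methoxy-2,3-dimethyl-8-(3-methylbut-2-en-1-yl)-4-oxo-3,4-dihydro-2H-chromen-6-yl]octanoic acid
Conditions: Me3SnOH (6 equiv), ClCH2CH2Cl, 80 °C; then cold 1 M HCl
Reagents that add atoms: trimethyltin hydroxide, C[Sn](C)(C)O
Why: Trimethyltin hydroxide cleaves the methyl ester through a tin carboxylate under near-neutral conditions, which avoids the hydroxide-induced retro-oxa-Michael opening of the 5-hydroxychromanone that would scramble C2 and C3.

Compound list
1 | 4-hydroxy-2,6-dimethoxybenzaldehyde | COc1cc(O)cc(OC)c1C=O | starting material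
2 | benzyl bromide | BrCc1ccccc1 | starting material
3 | 4-(benzyloxy)-2,6-dimethoxybenzaldehyde | COc1cc(OCc2ccccc2)cc(OC)c1C=O | intermediate
4 | trimethyl phosphonoacetate | COC(=O)CP(=O)(OC)OC | starting material
5 | methyl (E)-3-[4-(benzyloxy)-2,6-dimethoxyphenyl]prop-2-enoate | COC(=O)/C=C/c1c(OC)cc(OCc2ccccc2)cc1OC | intermediate
6 | n-pentylmagnesium bromide | CCCCC[Mg]Br | starting material
7 | methyl (3R)-3-[4-(benzyloxy)-2,6-dimethoxyphenyl]octanoate | CCCCC[C@H](CC(=O)OC)c1c(OC)cc(OCc2ccccc2)cc1OC | intermediate
8 | methyl (3R)-3-(4-hydroxy-2,6-dimethoxyphenyl)octanoate | CCCCC[C@H](CC(=O)OC)c1c(OC)cc(O)cc1OC | intermediate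
9 | oxalyl chloride | ClC(=O)C(=O)Cl | starting material
10 | methyl (3R)-3-{4-[(chlorooxalyl)oxy]-2,6-dimethoxyphenyl}octanoate (aryl chlorooxalate, not isolated) | CCCCC[C@H](CC(=O)OC)c1c(OC)cc(OC(=O)C(=O)Cl)cc1OC | intermediate
11 | methyl (3R)-3-(4,6-dimethoxy-2,3-dioxo-2,3-dihydro-1-benzofuran-5-yl)octanoate | CCCCC[C@H](CC(=O)OC)c1c(OC)cc2OC(=O)C(=O)c2c1OC | intermediate
12 | buta-1,2-diene | C=C=CC | starting material
13 | methyl (3R)-3-[(2R)-5,7-dimethoxy-2-methyl-3-methylidene-4-oxo-3,4-dihydro-2H-chromen-6-yl]octanoate | CCCCC[C@H](CC(=O)OC)c1c(OC)cc2O[C@H](C)C(=C)C(=O)c2c1OC | intermediate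
14 | methyl (3R)-3-[(2R,3S)-5,7-dimethoxy-2,3-dimethyl-4-oxo-3,4-dihydro-2H-chromen-6-yl]octanoate (cis, not isolated) | CCCCC[C@H](CC(=O)OC)c1c(OC)cc2O[C@H](C)[C@H](C)C(=O)c2c1OC | intermediate
15 | methyl (3R)-3-[(2R,3R)-5,7-dimethoxy-2,3-dimethyl-4-oxo-3,4-dihydro-2H-chromen-6-yl]octanoate (trans) | CCCCC[C@H](CC(=O)OC)c1c(OC)cc2O[C@H](C)[C@@H](C)C(=O)c2c1OC | intermediate
16 | methyl (3R)-3-[(2R,3R)-5-hydroxy-7-methoxy-2,3-dimethyl-4-oxo-3,4-dihydro-2H-chromen-6-yl]octanoate | CCCCC[C@H](CC(=O)OC)c1c(OC)cc2O[C@H](C)[C@@H](C)C(=O)c2c1O | intermediate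
17 | methyl (3R)-3-[(2R,3R)-8-bromo-5-hydroxy-7-methoxy-2,3-dimethyl-4-oxo-3,4-dihydro-2H-chromen-6-yl]octanoate | CCCCC[C@H](CC(=O)OC)c1c(OC)c(Br)c2O[C@H](C)[C@@H](C)C(=O)c2c1O | intermediate
18 | tributyl(3-methylbut-2-en-1-yl)stannane | CCCC[Sn](CCCC)(CCCC)CC=C(C)C | starting material
19 | methyl (3R)-3-[(2R,3R)-5-hydroxy-7-methoxy-2,3-dimethyl-8-(3-methylbut-2-en-1-yl)-4-oxo-3,4-dihydro-2H-chromen-6-yl]octanoate | CCCCC[C@H](CC(=O)OC)c1c(O)c2c(c(CC=C(C)C)c1OC)O[C@H](C)[C@@H](C)C2=O | intermediate
20 | (3R)-3-[(2R,3R)-5-hydroxy-7-methoxy-2,3-dimethyl-8-(3-methylbut-2-en-1-yl)-4-oxo-3,4-dihydro-2H-chromen-6-yl]octanoic acid | CCCCC[C@H](CC(=O)O)c1c(O)c2c(c(CC=C(C)C)c1OC)O[C@H](C)[C@@H](C)C2=O | target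

Total step count: 11. Longest linear sequence: 11 steps (1 to 20).

Steps most likely to fail

Step 6 (Proposed new method). The nickel may fail to insert and decarbonylate cleanly (slow oxidative addition, CO poisoning of the catalyst), the allene may oligomerise, the facial control may be poor at the temperature that decarbonylation needs, or the exocyclic alkene may migrate into the ring and erase C2. The fallback keeps the five-to-six ring expansion but uses known reaction types only; it sets out from 8 and comes back at 15. Friedel–Crafts acylation of 8 with 2-chloropropanoyl chloride (TiCl4, CH2Cl2, 0 °C) ortho to the phenol and closure with NaOAc in EtOH would give the 2-methylbenzofuran-3(2H)-one F1. Its lithium enolate (LiN(SiMe3)2, THF, −78 °C) would add to acetaldehyde at C2 and be trapped with Ac2O as the 2-(1-acetoxyethyl)-2-methylbenzofuranone F2. SmI2 (THF–MeOH, −78 °C) would cleave the α-aryloxy C–O bond, and the β-acetoxy enolate so formed would eliminate to the ortho-(E)-2-methylbut-2-enoylphenol F3. Without isolation, F3 would close under (−)-quinine catalysis (chlorobenzene, rt) by 6-endo oxa-Michael addition, the ring oxygen having moved from the old C2 to the inserted carbon and the cinchona base setting C2 by analogy with closely related ortho-tigloyl phenols. Amine equilibration as in step 7 then returns to 15.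

Step 3. Conjugate addition to a β-aryl enoate whose aryl group is electron-rich and doubly ortho-substituted may be slow, and competing uncatalysed addition would lower the facial selectivity. The fallback replaces catalyst control by auxiliary control; it sets out from 3 and comes back at 7. Olefination of 3 with diethyl {2-oxo-2-[(4R)-2-oxo-4-phenyl-1,3-oxazolidin-3-yl]ethyl}phosphonate (LiCl, i-Pr2NEt, MeCN) would give the N-enoyl oxazolidinone F4. n-Pentylmagnesium bromide with CuBr·SMe2 (THF, −40 °C) should add anti to the phenyl group of the magnesium-chelated s-cis imide and give the adduct F5 with the R benzylic centre. NaOMe in MeOH (0 °C) would then release methyl ester 7 and the auxiliary.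

Step 10. Allyl transposition during transfer of the prenyl group from tin to palladium may give the 1,1-dimethylallyl isomer, and oxidative addition at the hindered bromide may be slow enough for protodestannylation to compete. The fallback installs the prenyl group in two stages; it sets out from 17 and comes back at 19. Stille coupling of 17 with allyltributylstannane (Pd2(dba)3, P(t-Bu)3, toluene, 90 °C), where allyl transposition is degenerate, would give the 8-allyl chromanone F6. Cross-metathesis with excess 2-methylbut-2-ene (second-generation Grubbs catalyst, CH2Cl2, 40 °C) would convert allyl into prenyl and return to 19.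

Further compounds
F1 | step 6 | methyl (3R)-3-(4,6-dimethoxy-2-methyl-3-oxo-2,3-dihydro-1-benzofuran-5-yl)octanoate (both C2 epimers) | CCCCC[C@H](CC(=O)OC)c1c(OC)cc2OC(C)C(=O)c2c1OC
F2 | step 6 | methyl (3R)-3-{2-[1-(acetyloxy)ethyl]-4,6-dimethoxy-2-methyl-3-oxo-2,3-dihydro-1-benzofuran-5-yl}octanoate (diastereomer mixture) | CCCCC[C@H](CC(=O)OC)c1c(OC)cc2OC(C)(C(C)OC(C)=O)C(=O)c2c1OC
F3 | step 6 | methyl (3R)-3-{4-hydroxy-2,6-dimethoxy-3-[(E)-2-methylbut-2-enoyl]phenyl}octanoate | CCCCC[C@H](CC(=O)OC)c1c(OC)cc(O)c(C(=O)/C(C)=C/C)c1OC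
F4 | step 3 | (4R)-3-{(E)-3-[4-(benzyloxy)-2,6-dimethoxyphenyl]prop-2-enoyl}-4-phenyl-1,3-oxazolidin-2-one | O=C1OC[C@@H](c2ccccc2)N1C(=O)/C=C/c1c(OC)cc(OCc2ccccc2)cc1OC
F5 | step 3 | (4R)-3-{(3R)-3-[4-(benzyloxy)-2,6-dimethoxyphenyl]octanoyl}-4-phenyl-1,3-oxazolidin-2-one | O=C1OC[C@@H](c2ccccc2)N1C(=O)C[C@@H](CCCCC)c1c(OC)cc(OCc2ccccc2)cc1OC
F6 | step 10 | methyl (3R)-3-[(2R,3R)-5-hydroxy-7-methoxy-2,3-dimethyl-4-oxo-8-(prop-2-en-1-yl)-3,4-dihydro-2H-chromen-6-yl]octanoate | CCCCC[C@H](CC(=O)OC)c1c(OC)c(CC=C)c2O[C@H](C)[C@@H](C)C(=O)c2c1O
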